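The target is read as the ring-opened, C7-reduced form of a 3a-methoxy-2-aryl-2,3-dihydrobenzofuran-6-one: its quaternary C4(OMe) of the dienone ring carries C8, the neighbouring C5 carries oxygen, and C7 is benzylic and para to the phenol OH, so an O5–C7 dihydrofuran ring can be closed and later reopened. One chiral-acid-catalysed cationic (3+2) cycloaddition of (E)-isoeugenol to a 2-allyl quinone monoketal ionised at C4 forms C4–C8 and C7–O5 and sets C4 and C8. The precursor is the C4 dimethyl ketal with its free carbonyl at C5 and a methyl enol ether at C1, which steers the alkene to C4.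

Key step: step 4

Remarks on the chemistry (assumptions):
- Locants: ring C1–C6 and side chain C7–C9 are numbered as in the target (C1 carbonyl, C2 allyl-bearing, C4 quaternary, C5 enol-ether carbon, C7 benzylic CH2, C8 CH(CH3)); O1 and O5 are the oxygens on C1 and C5.
- Precursor design: the ketal keeps the 2-allyl-4,4-dimethoxycyclohexadienone skeleton oxygenated at C1 and C5, but the methyl sits on O1 and the free carbonyl on C5 (compound 6), not the reverse as in 2-allyl-4,4,5-trimethoxycyclohexa-2,5-dienone; the alkene adds reversibly and the adduct that cyclises is the one formed next to the free carbonyl, which is C2 with C1=O (the known course of that ketal with (E)-propenylarenes, to 3a-allyl-5-methoxy hydrobenzofuranones) and C4 with C5=O, and the methyl then leaves from an oxocarbenium ion and not from a trialkyloxonium ion.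
- The catalyst enantiomer that gives 9 is chosen by trial, and (E)-isoeugenol is bought as the pure trans isomer.

Step 1
Reactants: 1 4-bromo-2,5-dimethoxybenzaldehyde; 2 allyltributylstannane
Product: 3 4-allyl-2,5-dimethoxybenzaldehyde
Conditions: Pd(PPh3)4 (5 mol %), PhMe, 100 °C
Reagents that add atoms: none
Why: Migita–Kosugi–Stille cross-coupling: oxidative addition into the C–Br bond para to the formyl group, allyl transfer from tin and reductive elimination under neutral conditions, which tolerate the aldehyde and should not move the allyl double bond into conjugation; no stereocentre is formed.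

Step 2
Reactants: 3 4-allyl-2,5-dimethoxybenzaldehyde
Product: 5 4-allyl-2,5-dimethoxyphenol, via aryl formate 4 (not isolated)
Conditions: 35% aq. H2O2, H2SO4 (cat.), MeOH, rt
Reagents that add atoms: hydrogen peroxide, OO
Why: Acid-catalysed Dakin oxidation (Baeyer–Villiger-type aryl migration in the hydroperoxide adduct, favoured by the electron-rich ortho-methoxylated ring), the formate 4 being methanolysed in the same pot; the monosubstituted alkene is inert to uncatalysed H2O2.

Step 3
Reactants: 5 4-allyl-2,5-dimethoxyphenol
Product: 6 4-allyl-3,6,6-trimethoxycyclohexa-2,4-dien-1-one (target locants: C5=O, C4(OMe)2, C1–OMe, C2-allyl)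
Conditions: PhI(OAc)2, MeOH, −20 → 0 °C; NaHCO3 work-up; kept cold and dilute, used at once
Reagents that add atoms: methanol, CO
Why: Oxidative dearomatisation of a 2-methoxyphenol with a λ3-iodane to a masked o-benzoquinone: ligand exchange at iodine and loss of PhI give the phenoxonium ion, which methanol should capture at the methoxy-bearing ortho carbon (C4), the oxocarbenium-stabilised position that leaves a vinylogous ester; no stereocentre is formed.

Step 4
Reactants: 6 4-allyl-3,6,6-trimethoxycyclohexa-2,4-dien-1-one; 7 (E)-isoeugenol
Product: 9 (2S,3R,3aR)-5-allyl-2-(4-hydroxy-3-methoxyphenyl)-3a-methoxy-3-methyl-3,3a-dihydrobenzofuran-6(2H)-one, via dimethyl ketal 8 (not isolated)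
Conditions: 3,3′-bis(2,4,6-triisopropylphenyl)-BINOL N-triflylphosphoramide (10 mol %; the antipode that gives (2S,3R,3aR)-9), CH2Cl2, −60 → −30 °C; then PPTS (cat.), THF/H2O, 0 °C
Reagents that add atoms: water, O
Why: Proposed new method: the chiral acid ionises the C4 ketal of 6 to a methoxy-stabilised phenoxonium-type cation paired with the chiral anion; C8 of 7 (the vinylogous para position of the phenol) adds to C4, the C7 p-hydroxybenzyl cation (a protonated quinone methide) is captured by the neighbouring C5 carbonyl oxygen in a 5-exo-trig closure of the dihydrofuran ring, and the resulting 1,3-dialkoxyallyl cation across C5–C6–C1 takes up the liberated methanol at C1 as ketal 8, so the acid turns over, before mild aqueous acid hydrolyses 8 to the C1 ketone (C6 of the benzofuranone). The closest known reactions are the acid-promoted, racemic (3+2) cycloadditions of quinone monoketals with (E)-propenylarenes to hydrobenzofuranones and the chiral-phosphoric-acid-catalysed quinone (3+2) annulations with hydroxystyrenes that give aromatic dihydrobenzofurans; new here are the C5-oxo ketal, the dearomatised product and the asymmetric control. C3a (= C4) is set by the face of the planar cation left open by the chiral anion, which also hydrogen-bonds the phenol OH of 7; C3 (= C8) is set in the same bond-forming event, the compact endo-aryl approach (aryl stacked over the C5–C6–C1 vinylogous ester, O5 aligned with C7) turning the C8 methyl away from the ring and so syn to the 3a-methoxy group, which is the 4S,8R relation of the target; C2 (= C7) follows from the E alkene and from thermodynamics, since the C7–O bond reopens reversibly under the acid and should settle trans to methyl. The step needs site selectivity for C4 over C2 and C6, secured because only the C4 adduct has a carbonyl oxygen at hand for ring closure (C6 is the electron-rich α-carbon of the vinylogous ester, C2 adducts can only revert), and face selectivity at both partners, which rests on the hydrogen-bonded ion pair.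

Step 5
Reactants: 9 (2S,3R,3aR)-5-allyl-2-(4-hydroxy-3-methoxyphenyl)-3a-methoxy-3-methyl-3,3a-dihydrobenzofuran-6(2H)-one
Product: 11 (4S)-2-allyl-5-hydroxy-4-[(2R)-1-(4-hydroxy-3-methoxyphenyl)propan-2-yl]-4-methoxycyclohexa-2,5-dien-1-one, via quinone methide 10 (not isolated)
Conditions: NaBH4, 1 M aq. NaOH, EtOH/THF, 0 °C → rt; then aq. HCl to pH 4
Reagents that add atoms: none
Why: Phenoxide-triggered 1,6-elimination (E1cB) expels the vinylogous carboxylate from C7 to give p-quinone methide 10, which borohydride reduces by 1,6-hydride addition at C7 (the standard reductive trapping of quinone methides), while the vinylogous-ester carbonyl of 9 and the dione enolate formed are too electron-rich to be reduced at this temperature; C4 and C8 are not touched and C7 ceases to be stereogenic.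

Step 6
Reactants: 11 (4S)-2-allyl-5-hydroxy-4-[(2R)-1-(4-hydroxy-3-methoxyphenyl)propan-2-yl]-4-methoxycyclohexa-2,5-dien-1-one
Product: 12 (4S)-2-allyl-4-[(2R)-1-(4-hydroxy-3-methoxyphenyl)propan-2-yl]-4,5-dimethoxycyclohexa-2,5-dien-1-one (CNP0370214.1)
Conditions: TMSCHN2 (1.1 equiv), MeOH/PhMe 1:4, 0 °C
Reagents that add atoms: trimethylsilyldiazomethane, C[Si](C)(C)C=[N+]=[N-]
Why: Diazoalkane O-methylation of a vinylogous acid: the enol (pKa about 5) protonates the reagent while the guaiacol OH (pKa about 10) should not at 0 °C, and methylation is expected mainly at O5 because the 5-hydroxy-2,5-dienone tautomer (C1=O conjugated with C2=C3, OH hydrogen-bonded to the C4 methoxy group) should dominate, the O1 enol ether being the likely by-product; no stereocentre is touched.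

Compound list
1 | 4-bromo-2,5-dimethoxybenzaldehyde | COc1cc(C=O)c(OC)cc1Br | starting material
2 | allyltributylstannane | C=CC[Sn](CCCC)(CCCC)CCCC | starting material
3 | 4-allyl-2,5-dimethoxybenzaldehyde | COc1cc(C=O)c(OC)cc1CC=C | intermediate
4 | 4-allyl-2,5-dimethoxyphenyl formate (not isolated) | COc1cc(OC=O)c(OC)cc1CC=C | intermediate
5 | 4-allyl-2,5-dimethoxyphenol | COc1cc(O)c(OC)cc1CC=C | intermediate
6 | 4-allyl-3,6,6-trimethoxycyclohexa-2,4-dien-1-one | C=CCC1=CC(OC)(OC)C(=O)C=C1OC | intermediate
7 | (E)-isoeugenol | C/C=C/c1ccc(O)c(OC)c1 | starting material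
8 | 4-[(2S,3R,3aR)-5-allyl-3a,6,6-trimethoxy-3-methyl-2,3,3a,6-tetrahydrobenzofuran-2-yl]-2-methoxyphenol (not isolated) | C=CCC1=C[C@@]2(OC)[C@H](C)[C@@H](c3ccc(O)c(OC)c3)OC2=CC1(OC)OC | intermediate
9 | (2S,3R,3aR)-5-allyl-2-(4-hydroxy-3-methoxyphenyl)-3a-methoxy-3-methyl-3,3a-dihydrobenzofuran-6(2H)-one | C=CCC1=C[C@@]2(OC)[C@H](C)[C@@H](c3ccc(O)c(OC)c3)OC2=CC1=O | intermediate
10 | (4S)-2-allyl-5-hydroxy-4-methoxy-4-[(2R)-1-(3-methoxy-4-oxocyclohexa-2,5-dien-1-ylidene)propan-2-yl]cyclohexa-2,5-dien-1-one (not isolated; present as its sodium enolate; exocyclic C=C geometry not defined) | C=CCC1=C[C@@](OC)([C@H](C)C=C2C=CC(=O)C(OC)=C2)C(O)=CC1=O | intermediate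
11 | (4S)-2-allyl-5-hydroxy-4-[(2R)-1-(4-hydroxy-3-methoxyphenyl)propan-2-yl]-4-methoxycyclohexa-2,5-dien-1-one (enol form of the cyclohex-2-ene-1,5-dione) | C=CCC1=C[C@@](OC)([C@H](C)Cc2ccc(O)c(OC)c2)C(O)=CC1=O | intermediate
12 | (4S)-2-allyl-4-[(2R)-1-(4-hydroxy-3-methoxyphenyl)propan-2-yl]-4,5-dimethoxycyclohexa-2,5-dien-1-one | C=CCC1=C[C@@](OC)([C@H](C)Cc2ccc(O)c(OC)c2)C(OC)=CC1=O | target

Total step count: 6. Longest linear sequence: 6 steps (1 → 3 → 5 → 6 → 9 → 11 → 12); 7 is bought and enters in step 4.

Steps most likely to fail

Step 4 (proposed new method). What may go wrong: the weakly basic α-keto ketal may ionise too slowly under the chiral acid; facial control may erode if the ion pair loosens; the alkene may add at C2 or C6; and 7 may dimerise under acid. Fallback, from 6 and 7 back to 9: the cycloaddition is run in its established racemic, achiral-acid-promoted form (TfOH or TMSOTf cat., MeCN, −40 °C, then the same aqueous acid work-up), which permits stronger acid and polar solvent. This should give 9 together with its enantiomer (2R,3S,3aS)-5-allyl-2-(4-hydroxy-3-methoxyphenyl)-3a-methoxy-3-methyl-3,3a-dihydrobenzofuran-6(2H)-one F1. The two are separated by preparative HPLC on a polysaccharide chiral stationary phase, and 9 is carried into step 5.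

Step 3. What may go wrong: methanol may capture the phenoxonium ion at the allyl-bearing carbon; the allylic CH2 may lose a proton to give a quinone methide; and the dienone may be lost by [4+2] dimerisation on concentration. Fallback, from 5 back to 9: Wessely acetoxylation (Pb(OAc)4, AcOH/CH2Cl2, 0 °C) delivers acetate from the metal to the methoxy-bearing ortho carbon and should give the o-quinol acetate 3-allyl-1,4-dimethoxy-6-oxocyclohexa-2,4-dien-1-yl acetate F2 (racemic). F2 ionises at C4 by loss of acetate, more readily than 6 loses methoxide, to the same cation. It is used in place of 6 under the conditions of step 4 and rejoins the route at 9.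

Step 6. What may go wrong: methylation may occur at O1 instead of O5 of the ambident vinylogous acid, and the phenol may be slowly methylated by excess reagent. Fallback, from 11 (or from a mixture of its two enol ethers) back to 12: HC(OMe)3, MeOH, PPTS (cat.), rt converts the dione, through the common 1,5-dimethoxyallyl cation, into the enol ether ketal 4-[(2R)-2-[(1S)-3-allyl-1,4,4,6-tetramethoxycyclohexa-2,5-dien-1-yl]propyl]-2-methoxyphenol F3. Brief treatment with dilute aqueous acid (PPTS, wet acetone, 0 °C) then ionises the ketal, and water should add at C1. C1 is the less hindered terminus, remote from the quaternary C4, and attack there restores the cross-conjugated dienone, giving 12.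

Further compounds
F1 | step 4 | (2R,3S,3aS)-5-allyl-2-(4-hydroxy-3-methoxyphenyl)-3a-methoxy-3-methyl-3,3a-dihydrobenzofuran-6(2H)-one | C=CCC1=C[C@]2(OC)[C@@H](C)[C@H](c3ccc(O)c(OC)c3)OC2=CC1=O
F2 | step 3 | 3-allyl-1,4-dimethoxy-6-oxocyclohexa-2,4-dien-1-yl acetate (racemic) | C=CCC1=CC(OC)(OC(C)=O)C(=O)C=C1OC
F3 | step 6 | 4-[(2R)-2-[(1S)-3-allyl-1,4,4,6-tetramethoxycyclohexa-2,5-dien-1-yl]propyl]-2-methoxyphenol | C=CCC1=C[C@@](OC)([C@H](C)Cc2ccc(O)c(OC)c2)C(OC)=CC1(OC)OC
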